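The earlier runs and the new flask were computed with made-up constants, and the scatter is random.

In a one-step world, with substrate + reagent + free catalyst → product + free catalyst and nothing else, I expected the flask to stop where the reagent gave out. That is the limiting reagent, charged at 0.0700 M against 0.10 M of substrate, so the ceiling was product 70.0 %.

common to all: substrate 0.10 M; free catalyst 0.37 mM

| flask | reagent | remark | time |
|---|---|---|---|
| gamma | 0.070 M | the very flask that is asked about, followed so far |  |
| beta | 0.035 M | run made earlier |  |
| flask | 0.0700 M |  | 40 min |

- gamma (time / min: product / %, substrate / %): 2.00: 12.1, 89.2; 6.00: 22.7, 76.5; 12.0: 29.4, 71.0; 15.0: 29.3, 68.5; 25.0: 34.1, 65.8; 30.0: 34.0, 65.4; 40.0: 34.5, 65.1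
- beta (time / min: product / %, substrate / %): 1.00: 3.7, 97.2; 3.00: 9.1, 90.6; 6.00: 13.8, 85.8; 8.00: 16.4, 83.4; 12.0: 19.8, 79.7; 15.0: 22.7, 79.0; 20.0: 24.3, 74.6

(scatter of a reading: 0.5 percentage points)

- product, in percent of the substrate first charged, at 40 min
- the option that brings most further product ("none" if no option brings more than 2 percentage points) (south-west / west / north-west / south / none)
- product present, with what was taken out counted in, in percent of the substrate first charged, after south-west
- product present, with what was taken out counted in, in percent of the substrate first charged, after west

- south-west: change nothing and wait 40 min more
- west: at 40 min take out 90 % of the product then present, then wait 40 min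
- north-west: at 40 min add reagent, 50.0 % of the amount charged, then wait 40 min
- south: at 40 min add free catalyst, 100 % of the amount charged, then wait 40 min

- removed product is counted in
- the analysis behind the earlier runs scatters by 0.5 percentage points, standard deviation
- candidate steps: substrate + reagent + free catalyst -> product + free catalyst; reagent + free catalyst -> spent catalyst
- additions bring no volume worth counting

1. The gamma readings did not reach that ceiling. Product stood at 34.1 %, 34.0 % and 34.5 % in its last readings, up to 40.0 min.

2. I added reagent + free catalyst → spent catalyst and wrote the reagent balance: charged reagent = reagent left + product + spent catalyst. With the whole catalyst charge counted as spent, gamma still held 50.2 % of its reagent, about half. So the gamma plateau was not the reagent ceiling.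

3. As written, both steps carry [reagent][free catalyst], and these divide out: each unit of [spent catalyst] formed lowers ln[substrate] by a fixed amount. I named this the bite, the logarithm of substrate charged over substrate left, per catalyst charged. The gamma plateau gave, as a reading, 1.16 mM⁻¹. In this rule reagent stands in the pace and not in the end point: beta, with half the reagent, held product 13.8 % at 6.00 min against gamma's 22.7 %.

4. My reckoning: waiting, removing product and adding reagent bring no new catalyst, so I counted no further bite for them. A second catalyst dose takes the same bite from the 65.1 % of substrate remaining, a gain of 23 percentage points. The 35.1 mM of reagent left in the flask covers that.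

5. The forecast gave 34.5 % now (34 % to 35 %), 34.7 % after south-west, 34.7 % after west, and south as best: “The flask has stalled because the catalyst is dead.” Its gain for south was roughly 20 points, below mine.

6. The flask gave 34.7 % now, 35.0 % after south-west and 35.0 % after west. Best was south, bringing 23 points, against 0.28 points for north-west.

    substrate + reagent + free catalyst → product + free catalyst, rate k1*[substrate]*[reagent]*[free catalyst]/(1 + ([substrate]/sat1)) (0.150 M, k = 5200 M⁻² min⁻¹)
    reagent + free catalyst → spent catalyst (k = 2.90 M⁻¹ min⁻¹)

The step to spent catalyst held this flask down: the run without that step reached product 65.8 % at 40 min instead of 34.7 %, the largest single effect. The bite then serves a second flask, charged with 0.0015 M of free catalyst. By the bite that charge is good for product 82.5 %, above the reagent ceiling of 70.0 %, so I looked to the ceiling. At 40 min that flask held product 68.6 %, with reagent down to 0.75 % of its charge and free catalyst still at 40.0 % of its charge.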